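**Plan**
- Retrosynthesis: first the two aryl ether bonds O–C8 of the side arms are cut (each arm goes back to a lactate-derived α-mesyloxy aryl ketone), then, in one stroke, the two C–C bonds C2–C3 and C4–C5 of the oxolane.
- Enabling feature: C2 and C5 of the oxolane are both benzylic and both bonded to O1, so C2–O1–C5 is a 1,3-diaryl carbonyl ylide (from a 2,3-diaryloxirane by C–C cleavage); C3/C4 with their trans methyls are an (E)-alkene.
- The alkene is used at the fumaroyl oxidation level (two N-acyl bornane-10,2-sultams as activating groups and auxiliaries). The ylide carries two differently masked phenols (allyl, benzyl) and a temporary ortho-bromine on one ring.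
- Forward: oxirane (sulfonium ylide epoxidation) → photosensitised (3+2) cycloaddition closes the only new ring with all four ring stereocentres → C(=O)N → CH2OH → CH2OMs → CH3 → first phenol freed, arm 1 → second phenol freed (bromine lost), arm 2.
- Stereochemistry: 2,5-cis from the W-shaped ylide, 3,4-trans from the E-alkene, absolute sense from the sultams, the choice of which aryl lies cis to its neighbour from the bromine; C8 of each arm by SN2 inversion, C7 by chelation-controlled (erythro arm) or Felkin–Anh (threo arm) hydride delivery.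

Key step: step 11

Remark (target as read): (2S,3S,4S,5R)-oxolane with the aryls 2,5-cis and the methyls 3,4-trans; the C2 aryl (trans to 3-CH3) carries the (1R,2S)-erythro arm, the C5 aryl (cis to 4-CH3) the (1R,2R)-threo arm.
Remark (assumption): the (2R)-sultam is chosen because uncatalysed cycloadditions to N-enoyl-(2R)-bornane-10,2-sultams take place on the Cα-re face, which is the face required here; should the sense be opposite for this dipole, the antipodal sultam would be used in the same way.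

**Step 1**
Reactants: 1 methyl (R)-lactate
Product: 2 (2R)-2-hydroxy-N-methoxy-N-methylpropanamide
Conditions: MeNH(OMe)·HCl, iPrMgCl, THF, −20 to 0 °C
Reagents that add atoms: N,O-dimethylhydroxylamine hydrochloride, CNOC.Cl
Why: Weinreb amide formation by aminolysis of the ester with the chloromagnesium amide, which does not touch the carbinol stereocentre.

**Step 2**
Reactants: 2 (2R)-2-hydroxy-N-methoxy-N-methylpropanamide
Product: 3 (2R)-1-(3,4-dimethoxyphenyl)-2-hydroxypropan-1-one
Conditions: (3,4-dimethoxyphenyl)magnesium bromide (2.5 equiv), THF, 0 °C to rt; aq. NH4Cl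
Reagents that add atoms: (3,4-dimethoxyphenyl)magnesium bromide, COc1ccc([Mg]Br)cc1OC
Why: Weinreb ketone synthesis; the magnesium chelate of the alkoxide-bearing amide collapses to the ketone only on work-up, so over-addition and enolisation of the stereocentre should be avoided.

**Step 3**
Reactants: 3 (2R)-1-(3,4-dimethoxyphenyl)-2-hydroxypropan-1-one
Product: 4 (2R)-1-(3,4-dimethoxyphenyl)-1-oxopropan-2-yl methanesulfonate
Conditions: MsCl, Et3N, CH2Cl2, −20 to 0 °C
Reagents that add atoms: methanesulfonyl chloride, CS(=O)(=O)Cl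
Why: O-sulfonylation of the secondary alcohol with retention gives an α-keto sulfonate that is activated for SN2 displacement.

**Step 4**
Reactants: 5 ethyl (S)-lactate
Product: 6 (2S)-2-hydroxy-N-methoxy-N-methylpropanamide
Conditions: MeNH(OMe)·HCl, iPrMgCl, THF, −20 to 0 °C
Reagents that add atoms: N,O-dimethylhydroxylamine hydrochloride, CNOC.Cl
Why: Weinreb amide formation as in step 1, in the enantiomeric series.

**Step 5**
Reactants: 6 (2S)-2-hydroxy-N-methoxy-N-methylpropanamide
Product: 7 (2S)-1-(3,4-dimethoxyphenyl)-2-hydroxypropan-1-one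
Conditions: (3,4-dimethoxyphenyl)magnesium bromide (2.5 equiv), THF, 0 °C to rt; aq. NH4Cl
Reagents that add atoms: (3,4-dimethoxyphenyl)magnesium bromide, COc1ccc([Mg]Br)cc1OC
Why: Weinreb ketone synthesis as in step 2.

**Step 6**
Reactants: 7 (2S)-1-(3,4-dimethoxyphenyl)-2-hydroxypropan-1-one
Product: 8 (2S)-1-(3,4-dimethoxyphenyl)-1-oxopropan-2-yl methanesulfonate
Conditions: MsCl, Et3N, CH2Cl2, −20 to 0 °C
Reagents that add atoms: methanesulfonyl chloride, CS(=O)(=O)Cl
Why: O-sulfonylation with retention as in step 3.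

**Step 7**
Reactants: 9 2-bromo-4-hydroxy-5-methoxybenzaldehyde (6-bromovanillin)
Product: 10 4-(allyloxy)-2-bromo-5-methoxybenzaldehyde
Conditions: allyl bromide, K2CO3, DMF, rt
Reagents that add atoms: allyl bromide, C=CCBr
Why: Williamson etherification of the phenol installs the first of the two orthogonal phenol masks on the ring that carries the temporary bromine.

**Step 8**
Reactants: 11 [4-(benzyloxy)-3-methoxyphenyl]methanol
Product: 12 1-[4-(benzyloxy)-3-methoxybenzyl]thiolan-1-ium tetrafluoroborate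
Conditions: tetrahydrothiophene, 48% aq. HBF4, rt
Reagents that add atoms: tetrahydrothiophene, C1CCSC1; tetrafluoroboric acid, [H+].F[B-](F)(F)F
Why: the acid ionises the 4-alkoxybenzyl alcohol and the stabilised benzylic cation is captured by the sulfide, a known way to benzylsulfonium salts of electron-rich arenes.

**Step 9**
Reactants: 10 4-(allyloxy)-2-bromo-5-methoxybenzaldehyde; 12 1-[4-(benzyloxy)-3-methoxybenzyl]thiolan-1-ium tetrafluoroborate
Product: 14 trans-2-[4-(allyloxy)-2-bromo-5-methoxyphenyl]-3-[4-(benzyloxy)-3-methoxyphenyl]oxirane (racemic), via sulfonium ylide 13 (not isolated)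
Conditions: KOH, MeCN/H2O (9:1), 0 °C to rt; filtration through basic Al2O3
Reagents that add atoms: none
Why: Corey–Chaykovsky-type epoxidation with a semi-stabilised benzylic sulfonium ylide should give mainly the trans-oxirane; its configuration is erased in step 11, so neither the cis/trans ratio nor the racemic nature matters.

**Step 10**
Reactants: 15 (2R)-bornane-10,2-sultam (two equivalents); 16 fumaryl chloride (one equivalent)
Product: 18 N,N'-fumaroylbis[(2R)-bornane-10,2-sultam], via sodium sultamide 17 (not isolated)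
Conditions: 15 (2.0 equiv), NaH (2.2 equiv), toluene, rt; then 16 (1.0 equiv), 0 °C to rt
Reagents that add atoms: (2R)-bornane-10,2-sultam (the second equivalent of 15), O=S1(=O)C[C@]23CC[C@H](C[C@H]2N1)C3(C)C
Why: twofold N-acylation, in which each of the two acid chloride groups of 16 acylates one molecule of the sodium salt of the sultam, so that two molecules of 15 are built into the crystalline C2-symmetric (E)-bis-imide with the alkene geometry retained.

**Step 11**
Reactants: 14 trans-2-[4-(allyloxy)-2-bromo-5-methoxyphenyl]-3-[4-(benzyloxy)-3-methoxyphenyl]oxirane; 18 N,N'-fumaroylbis[(2R)-bornane-10,2-sultam]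
Product: 20 N,N'-{[(2S,3S,4S,5R)-2-(4-allyloxy-2-bromo-5-methoxyphenyl)-5-(4-benzyloxy-3-methoxyphenyl)oxolane-3,4-diyl]dicarbonyl}bis[(2R)-bornane-10,2-sultam], via carbonyl ylide 19 (not isolated)
Conditions: 9,10-dicyanoanthracene (5 mol %), 14 (1.5 equiv), MeCN/CH2Cl2, 420 nm LEDs, rt, argon; chromatography, then crystallisation
Reagents that add atoms: none
Why: Electron transfer from 14 to the excited dicyanoanthracene gives the oxirane radical cation, whose C–C bond breaks, and back electron transfer delivers carbonyl ylide 19, which adds suprafacially across the C=C bond of 18 in a concerted 1,3-dipolar (3+2) cycloaddition. The closest known reaction type is the dicyanoarene-sensitised cycloaddition of carbonyl ylides from 2,3-diaryloxiranes to fumarates, used for 2,5-diaryloxolane lignans, combined with the uncatalysed, auxiliary-controlled cycloadditions of N-enoyl bornane-10,2-sultams. The oxolane is closed intermolecularly by simultaneous formation of C2–C3 and C4–C5 (five-membered ring from a three-atom 4π dipole and a two-atom 2π partner, not by cyclisation of a chain). C2 and C5 should become cis because the ylide reacts in its exo,exo (W) form, C3 and C4 trans because the E geometry of 18 is retained, and their absolute configuration should follow from attack on the Cα-re face of each N-enoyl sultam unit, the other face being shielded by the auxiliary. The step also needs orientation selectivity, that is, which aryl ends up cis to the neighbouring acyl group: the endo acyl group should avoid the terminus with the twisted ortho-bromoaryl ring and lie under the planar benzyloxyaryl ring, making the C4 acyl cis to the C5 aryl and the C3 acyl trans to the C2 bromoaryl. There is no regiochemical issue because 18 is C2-symmetric, and the bromine next to the ring should make the orientation isomer separable.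

**Step 12**
Reactants: 20 bis(N-acylsultam) cycloadduct
Product: 21 [(2S,3R,4R,5R)-2-(4-allyloxy-2-bromo-5-methoxyphenyl)-5-(4-benzyloxy-3-methoxyphenyl)oxolane-3,4-diyl]dimethanol
Conditions: LiAlH4, THF, 0 °C
Reagents that add atoms: none
Why: reductive cleavage of the N-acyl sultams by LiAlH4 gives the primary alcohols and returns the auxiliary 15, while allyl and benzyl ethers and the aryl bromide should persist at 0 °C.

**Step 13**
Reactants: 21 diol
Product: 22 [(2S,3R,4R,5R)-2-(4-allyloxy-2-bromo-5-methoxyphenyl)-5-(4-benzyloxy-3-methoxyphenyl)oxolane-3,4-diyl]bis(methylene) dimethanesulfonate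
Conditions: MsCl, Et3N, CH2Cl2, 0 °C
Reagents that add atoms: methanesulfonyl chloride, CS(=O)(=O)Cl
Why: sulfonylation of both primary alcohols; the trans arrangement of the two arms prevents cyclisation to a fused bis-ether.

**Step 14**
Reactants: 22 bis-mesylate
Product: 23 (2S,3S,4S,5R)-2-(4-allyloxy-2-bromo-5-methoxyphenyl)-5-(4-benzyloxy-3-methoxyphenyl)-3,4-dimethyloxolane
Conditions: LiBHEt3, THF, 0 °C to rt
Reagents that add atoms: none
Why: SN2 displacement of the primary sulfonates by hydride converts both former acyl carbons into the methyl groups without touching a stereocentre, the standard end of diester-based oxolane lignan syntheses.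

**Step 15**
Reactants: 23 allyl ether
Product: 24 4-[(2S,3S,4S,5R)-5-(4-benzyloxy-3-methoxyphenyl)-3,4-dimethyloxolan-2-yl]-5-bromo-2-methoxyphenol
Conditions: Pd(PPh3)4 (5 mol %), morpholine, THF, rt
Reagents that add atoms: none
Why: Tsuji–Trost deallylation (π-allyl palladium formation, capture by morpholine) frees only the phenol of the C2 aryl; at rt insertion into the hindered, electron-rich aryl bromide should be much slower.

**Step 16**
Reactants: 24 bromophenol; 4 (2R)-1-(3,4-dimethoxyphenyl)-1-oxopropan-2-yl methanesulfonate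
Product: 25 (2S)-2-{4-[(2S,3S,4S,5R)-5-(4-benzyloxy-3-methoxyphenyl)-3,4-dimethyloxolan-2-yl]-5-bromo-2-methoxyphenoxy}-1-(3,4-dimethoxyphenyl)propan-1-one
Conditions: BEMP (2-tert-butylimino-2-diethylamino-1,3-dimethylperhydro-1,3,2-diazaphosphorine), CH2Cl2, rt
Reagents that add atoms: none
Why: SN2 displacement of the α-keto mesylate by the phenoxide with inversion (R to S) sets C8 of the first arm; the non-nucleophilic phosphazene base is used to avoid enolisation of the product.

**Step 17**
Reactants: 25 α-aryloxy ketone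
Product: 26 (1R,2S)-2-{4-[(2S,3S,4S,5R)-5-(4-benzyloxy-3-methoxyphenyl)-3,4-dimethyloxolan-2-yl]-5-bromo-2-methoxyphenoxy}-1-(3,4-dimethoxyphenyl)propan-1-ol (erythro)
Conditions: Zn(BH4)2, Et2O, −20 to 0 °C
Reagents that add atoms: none
Why: Cram-chelate reduction: zinc bridges the carbonyl and aryloxy oxygens and hydride enters from the side of H, opposite to CH3, which should give the (1R,2S)-erythro alcohol.

**Step 18**
Reactants: 26 erythro alcohol
Product: 27 (1R,2S)-1-(3,4-dimethoxyphenyl)-2-{4-[(2S,3S,4S,5R)-5-(4-hydroxy-3-methoxyphenyl)-3,4-dimethyloxolan-2-yl]-2-methoxyphenoxy}propan-1-ol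
Conditions: H2 (1 atm), Pd/C, NaOAc, EtOAc/MeOH, rt
Reagents that add atoms: none
Why: hydrogenolysis removes the benzyl ether and the helper bromine in one operation; the acetate buffer takes up HBr so that the acid-labile benzylic ether bonds of the oxolane and the benzylic carbinol should survive.

**Step 19**
Reactants: 27 phenol; 8 (2S)-1-(3,4-dimethoxyphenyl)-1-oxopropan-2-yl methanesulfonate
Product: 28 (2R)-1-(3,4-dimethoxyphenyl)-2-{4-[(2R,3S,4S,5S)-5-(4-{[(1R,2S)-1-(3,4-dimethoxyphenyl)-1-hydroxypropan-2-yl]oxy}-3-methoxyphenyl)-3,4-dimethyloxolan-2-yl]-2-methoxyphenoxy}propan-1-one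
Conditions: BEMP, CH2Cl2, rt
Reagents that add atoms: none
Why: SN2 etherification with inversion (S to R) as in step 16 sets C8 of the second arm; the secondary alcohol of the first arm is not deprotonated under these conditions.

**Step 20**
Reactants: 28 α-aryloxy ketone
Product: 29 (1R,2S)-1-(3,4-dimethoxyphenyl)-2-[4-[(2S,3S,4S,5R)-5-[4-[[(1R,2R)-1-(3,4-dimethoxyphenyl)-1-hydroxypropan-2-yl]oxy]-3-methoxyphenyl]-3,4-dimethyloxolan-2-yl]-2-methoxyphenoxy]propan-1-ol (target)
Conditions: borohydride on Amberlite IRA-400 resin (BH4− form), MeOH, 0 °C to rt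
Reagents that add atoms: none
Why: Felkin–Anh reduction: with a non-chelating ammonium counter-ion hydride adds anti to the C–OAr bond and past H, not CH3, which should give the (1R,2R)-threo arm, as known for this arm type with resin-bound borohydride.

**Compound list**
1 | methyl (R)-lactate | C[C@@H](O)C(=O)OC | starting material
2 | (2R)-2-hydroxy-N-methoxy-N-methylpropanamide | C[C@@H](O)C(=O)N(C)OC | intermediate
3 | (2R)-1-(3,4-dimethoxyphenyl)-2-hydroxypropan-1-one | C[C@@H](O)C(=O)c1ccc(OC)c(OC)c1 | intermediate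
4 | (2R)-1-(3,4-dimethoxyphenyl)-1-oxopropan-2-yl methanesulfonate | C[C@@H](OS(C)(=O)=O)C(=O)c1ccc(OC)c(OC)c1 | intermediate
5 | ethyl (S)-lactate | C[C@H](O)C(=O)OCC | starting material
6 | (2S)-2-hydroxy-N-methoxy-N-methylpropanamide | C[C@H](O)C(=O)N(C)OC | intermediate
7 | (2S)-1-(3,4-dimethoxyphenyl)-2-hydroxypropan-1-one | C[C@H](O)C(=O)c1ccc(OC)c(OC)c1 | intermediate
8 | (2S)-1-(3,4-dimethoxyphenyl)-1-oxopropan-2-yl methanesulfonate | C[C@H](OS(C)(=O)=O)C(=O)c1ccc(OC)c(OC)c1 | intermediate
9 | 2-bromo-4-hydroxy-5-methoxybenzaldehyde (6-bromovanillin) | O=Cc1cc(OC)c(O)cc1Br | starting material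
10 | 4-(allyloxy)-2-bromo-5-methoxybenzaldehyde | O=Cc1cc(OC)c(OCC=C)cc1Br | intermediate
11 | [4-(benzyloxy)-3-methoxyphenyl]methanol | OCc1ccc(OCc2ccccc2)c(OC)c1 | starting material
12 | 1-[4-(benzyloxy)-3-methoxybenzyl]thiolan-1-ium tetrafluoroborate | COc1cc(C[S+]2CCCC2)ccc1OCc1ccccc1.F[B-](F)(F)F | intermediate
13 | sulfonium ylide of 12 (formed in the flask) | COc1cc([CH-][S+]2CCCC2)ccc1OCc1ccccc1 | intermediate
14 | trans-2-[4-(allyloxy)-2-bromo-5-methoxyphenyl]-3-[4-(benzyloxy)-3-methoxyphenyl]oxirane (racemic; one enantiomer drawn) | C=CCOc1cc(Br)c([C@H]2O[C@@H]2c2ccc(OCc3ccccc3)c(OC)c2)cc1OC | intermediate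
15 | (2R)-bornane-10,2-sultam [(3aS,6R,7aR)] | O=S1(=O)C[C@]23CC[C@H](C[C@H]2N1)C3(C)C | starting material
16 | fumaryl chloride | O=C(Cl)/C=C/C(=O)Cl | starting material
17 | sodium salt of 15 (formed in the flask) | [Na+].O=S1(=O)C[C@]23CC[C@H](C[C@H]2[N-]1)C3(C)C | intermediate
18 | N,N'-fumaroylbis[(2R)-bornane-10,2-sultam] | O=C(/C=C/C(=O)N1[C@@H]2C[C@H]3CC[C@]2(CS1(=O)=O)C3(C)C)N1[C@@H]2C[C@H]3CC[C@]2(CS1(=O)=O)C3(C)C | intermediate
19 | carbonyl ylide from 14, exo,exo (W) form (formed in the flask) | C=CCOc1cc(Br)c(/C=[O+]/[CH-]c2ccc(OCc3ccccc3)c(OC)c2)cc1OC | intermediate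
20 | (2S,3S,4S,5R)-oxolane-3,4-dicarbonyl bis-sultam: aryls 2,5-cis, acyl groups 3,4-trans, C3 acyl trans to the C2 bromoaryl, C4 acyl cis to the C5 benzyloxyaryl | C=CCOc1cc(Br)c([C@H]2O[C@@H](c3ccc(OCc4ccccc4)c(OC)c3)[C@@H](C(=O)N5[C@@H]6C[C@H]7CC[C@]6(CS5(=O)=O)C7(C)C)[C@@H]2C(=O)N5[C@@H]6C[C@H]7CC[C@]6(CS5(=O)=O)C7(C)C)cc1OC | intermediate
21 | [(2S,3R,4R,5R)-2-(4-allyloxy-2-bromo-5-methoxyphenyl)-5-(4-benzyloxy-3-methoxyphenyl)oxolane-3,4-diyl]dimethanol | C=CCOc1cc(Br)c([C@H]2O[C@@H](c3ccc(OCc4ccccc4)c(OC)c3)[C@@H](CO)[C@@H]2CO)cc1OC | intermediate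
22 | bis(methanesulfonate) of 21 | C=CCOc1cc(Br)c([C@H]2O[C@@H](c3ccc(OCc4ccccc4)c(OC)c3)[C@@H](COS(C)(=O)=O)[C@@H]2COS(C)(=O)=O)cc1OC | intermediate
23 | (2S,3S,4S,5R)-2-(4-allyloxy-2-bromo-5-methoxyphenyl)-5-(4-benzyloxy-3-methoxyphenyl)-3,4-dimethyloxolane | C=CCOc1cc(Br)c([C@H]2O[C@@H](c3ccc(OCc4ccccc4)c(OC)c3)[C@@H](C)[C@@H]2C)cc1OC | intermediate
24 | 4-[(2S,3S,4S,5R)-5-(4-benzyloxy-3-methoxyphenyl)-3,4-dimethyloxolan-2-yl]-5-bromo-2-methoxyphenol | Oc1cc(Br)c([C@H]2O[C@@H](c3ccc(OCc4ccccc4)c(OC)c3)[C@@H](C)[C@@H]2C)cc1OC | intermediate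
25 | (2S)-aryloxy ketone: 24 etherified with the 1-(3,4-dimethoxyphenyl)-1-oxopropan-2-yl group | COc1ccc(C(=O)[C@H](C)Oc2cc(Br)c([C@H]3O[C@@H](c4ccc(OCc5ccccc5)c(OC)c4)[C@@H](C)[C@@H]3C)cc2OC)cc1OC | intermediate
26 | (1R,2S)-erythro alcohol from 25 | COc1ccc([C@@H](O)[C@H](C)Oc2cc(Br)c([C@H]3O[C@@H](c4ccc(OCc5ccccc5)c(OC)c4)[C@@H](C)[C@@H]3C)cc2OC)cc1OC | intermediate
27 | (1R,2S)-1-(3,4-dimethoxyphenyl)-2-{4-[(2S,3S,4S,5R)-5-(4-hydroxy-3-methoxyphenyl)-3,4-dimethyloxolan-2-yl]-2-methoxyphenoxy}propan-1-ol | COc1ccc([C@@H](O)[C@H](C)Oc2ccc([C@H]3O[C@@H](c4ccc(O)c(OC)c4)[C@@H](C)[C@@H]3C)cc2OC)cc1OC | intermediate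
28 | (2R)-aryloxy ketone: 27 etherified at the free phenol with the 1-(3,4-dimethoxyphenyl)-1-oxopropan-2-yl group | COc1ccc([C@@H](O)[C@H](C)Oc2ccc([C@H]3O[C@@H](c4ccc(O[C@H](C)C(=O)c5ccc(OC)c(OC)c5)c(OC)c4)[C@@H](C)[C@@H]3C)cc2OC)cc1OC | intermediate
29 | CNP0116650.9: (1R,2S)-1-(3,4-dimethoxyphenyl)-2-[4-[(2S,3S,4S,5R)-5-[4-[[(1R,2R)-1-(3,4-dimethoxyphenyl)-1-hydroxypropan-2-yl]oxy]-3-methoxyphenyl]-3,4-dimethyloxolan-2-yl]-2-methoxyphenoxy]propan-1-ol | COc1ccc([C@@H](O)[C@H](C)Oc2ccc([C@H]3O[C@@H](c4ccc(O[C@H](C)[C@H](O)c5ccc(OC)c(OC)c5)c(OC)c4)[C@@H](C)[C@@H]3C)cc2OC)cc1OC | target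

**Totals and risks**
Total step count: 20. Longest linear sequence: 12 steps (9 → 10 → 14 → 20 → 21 → 22 → 23 → 24 → 25 → 26 → 27 → 28 → 29).

Most likely to fail, first: step 11. The endo acyl group may not discriminate between the two ylide termini, or may even prefer the brominated one, so that the cycloadduct with the bromoaryl ring cis to its neighbouring acyl group forms in a large share. The fallback changes the assignment of the arms, not the conditions, and is possible because the two phenol masks are orthogonal. It sets out from 14 and 18 (step 11 run as written) and comes back at 29. The orientation isomer of the cycloadduct F1 is isolated; LiAlH4 gives the diol F2, MsCl/Et3N the bis-mesylate F3, LiBHEt3 the dimethyloxolane F4, and Pd(PPh3)4/morpholine the bromophenol F5. BEMP and the (S)-mesylate 8 give the (R)-aryloxy ketone F6, resin-bound borohydride the threo alcohol F7, and H2 over Pd/C with NaOAc the phenol F8. BEMP and the (R)-mesylate 4 then give the (S)-aryloxy ketone F9, and Zn(BH4)2 gives 29.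

Second: step 9. The doubly donor-activated oxirane may open or undergo Meinwald rearrangement in the aqueous hydroxide medium or on isolation. The fallback sets out from 11 and 10 and comes back at 14. Triphenylphosphine hydrobromide converts 11 into the benzylphosphonium bromide F10; Wittig olefination with 10 (t-BuOK, THF) gives the stilbene F11 (E isomer drawn; any Z isomer would give the cis-oxirane, which serves equally because the oxirane configuration is lost in step 11). Epoxidation with dimethyldioxirane in acetone at 0 °C, neutral and anhydrous, should take place at the electron-rich stilbene bond and not at the allyl group, and gives 14, used crude.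

Third: step 20. The Felkin–Anh transition state may not be preferred strongly enough over a chelated one, which would give the erythro epimer at C7 of the second arm at the last step. The fallback sets C7 by C–C bond formation; it sets out from 27 and comes back at 29. Etherification of 27 with ethyl (S)-2-(tosyloxy)propanoate (BEMP, inversion) gives the (R)-2-aryloxypropanoate F12, iBu2AlH at −78 °C gives the aldehyde F13, and chelation-controlled addition of (3,4-dimethoxyphenyl)magnesium bromide (MgBr2·OEt2, CH2Cl2, −78 °C) should give 29 with the threo arrangement.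

**Further compounds**
F1 | step 11 | orientation isomer of 20: (2S,3S,4S,5R)-oxolane-3,4-dicarbonyl bis-sultam with the benzyloxyaryl at C2 (trans to the C3 acyl) and the bromoaryl at C5 (cis to the C4 acyl) | COc1cc([C@H]2O[C@@H](c3cc(OC)c(OCC=C)cc3Br)[C@@H](C(=O)N5[C@@H]6C[C@H]7CC[C@]6(CS5(=O)=O)C7(C)C)[C@@H]2C(=O)N5[C@@H]6C[C@H]7CC[C@]6(CS5(=O)=O)C7(C)C)ccc1OCc1ccccc1
F2 | step 11 | [(2S,3R,4R,5R)-5-(4-allyloxy-2-bromo-5-methoxyphenyl)-2-(4-benzyloxy-3-methoxyphenyl)oxolane-3,4-diyl]dimethanol | COc1cc([C@H]2O[C@@H](c3cc(OC)c(OCC=C)cc3Br)[C@@H](CO)[C@@H]2CO)ccc1OCc1ccccc1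
F3 | step 11 | bis(methanesulfonate) of F2 | COc1cc([C@H]2O[C@@H](c3cc(OC)c(OCC=C)cc3Br)[C@@H](COS(C)(=O)=O)[C@@H]2COS(C)(=O)=O)ccc1OCc1ccccc1
F4 | step 11 | (2S,3S,4S,5R)-5-(4-allyloxy-2-bromo-5-methoxyphenyl)-2-(4-benzyloxy-3-methoxyphenyl)-3,4-dimethyloxolane | COc1cc([C@H]2O[C@@H](c3cc(OC)c(OCC=C)cc3Br)[C@@H](C)[C@@H]2C)ccc1OCc1ccccc1
F5 | step 11 | 4-[(2R,3S,4S,5S)-5-(4-benzyloxy-3-methoxyphenyl)-3,4-dimethyloxolan-2-yl]-5-bromo-2-methoxyphenol | COc1cc([C@H]2O[C@@H](c3cc(OC)c(O)cc3Br)[C@@H](C)[C@@H]2C)ccc1OCc1ccccc1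
F6 | step 11 | (2R)-aryloxy ketone: F5 etherified with the 1-(3,4-dimethoxyphenyl)-1-oxopropan-2-yl group | COc1cc([C@H]2O[C@@H](c3cc(OC)c(O[C@H](C)C(=O)c4ccc(OC)c(OC)c4)cc3Br)[C@@H](C)[C@@H]2C)ccc1OCc1ccccc1
F7 | step 11 | (1R,2R)-threo alcohol from F6 | COc1cc([C@H]2O[C@@H](c3cc(OC)c(O[C@H](C)[C@H](O)c4ccc(OC)c(OC)c4)cc3Br)[C@@H](C)[C@@H]2C)ccc1OCc1ccccc1
F8 | step 11 | (1R,2R)-1-(3,4-dimethoxyphenyl)-2-{4-[(2R,3S,4S,5S)-5-(4-hydroxy-3-methoxyphenyl)-3,4-dimethyloxolan-2-yl]-2-methoxyphenoxy}propan-1-ol | COc1cc([C@H]2O[C@@H](c3ccc(O[C@H](C)[C@H](O)c4ccc(OC)c(OC)c4)c(OC)c3)[C@@H](C)[C@@H]2C)ccc1O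
F9 | step 11 | (2S)-aryloxy ketone: F8 etherified at the free phenol with the 1-(3,4-dimethoxyphenyl)-1-oxopropan-2-yl group | COc1ccc(C(=O)[C@H](C)Oc2ccc([C@H]3O[C@@H](c4ccc(O[C@H](C)[C@H](O)c5ccc(OC)c(OC)c5)c(OC)c4)[C@@H](C)[C@@H]3C)cc2OC)cc1OC
F10 | step 9 | [4-(benzyloxy)-3-methoxybenzyl]triphenylphosphonium bromide | COc1cc(C[P+](c2ccccc2)(c2ccccc2)c2ccccc2)ccc1OCc1ccccc1.[Br-]
F11 | step 9 | (E)-1-[4-(allyloxy)-2-bromo-5-methoxyphenyl]-2-[4-(benzyloxy)-3-methoxyphenyl]ethene | C=CCOc1cc(Br)c(/C=C/c2ccc(OCc3ccccc3)c(OC)c2)cc1OC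
F12 | step 20 | ethyl (2R)-2-aryloxypropanoate: 27 etherified at the free phenol | COc1ccc([C@@H](O)[C@H](C)Oc2ccc([C@H]3O[C@@H](c4ccc(O[C@H](C)C(=O)OCC)c(OC)c4)[C@@H](C)[C@@H]3C)cc2OC)cc1OC
F13 | step 20 | (2R)-2-aryloxypropanal from F12 | COc1ccc([C@@H](O)[C@H](C)Oc2ccc([C@H]3O[C@@H](c4ccc(O[C@H](C)C=O)c(OC)c4)[C@@H](C)[C@@H]3C)cc2OC)cc1OC
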